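**Numbering used throughout** (full names and SMILES are in the list after the steps): 1 eugenol; 2 its benzyl ether; 3 bis(pinacolato)diboron; 4 (S)-secondary boronate; 5 4-bromo-2,6-dimethoxyphenol; 6 its benzyl ether; 7 tetravinylstannane; 8 vinyllithium; 9 vinylboron ate complex; 10 coupled secondary boronate; 11 chloroiodomethane; 12 chloromethyllithium; 13 chloromethylboron ate complex; 14 homologated primary boronate; 15 primary alcohol; 16 dibenzylated oxolane; 17 target.
Ring atoms of the target: O1, C2 (guaiacyl), C3 (methyl), C4 (syringylmethyl through C7), C5 (CH2).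

## Analysis of the target

CID53359708 is a 7,9′-epoxylignan built on a single oxolane ring. C2 carries the 4-hydroxy-3-methoxyphenyl (guaiacyl) ring, C3 a methyl group, C4 the 4-hydroxy-3,5-dimethoxybenzyl (syringylmethyl) group through the exocyclic methylene C7, and C5 is an unsubstituted CH2 next to O1. C2, C3 and C4 are contiguous stereocentres, all R, and each substituent is trans to its neighbour, which is also the thermodynamically preferred arrangement on the five-membered ring. C2 is a benzylic ether para to a phenol oxygen: it ionises under acid, is at risk under hydrogenolysis, and is the one centre that can be corrected by equilibration. C3 and C4 are purely alkyl-substituted, with no carbonyl or heteroatom nearby through which they could be set or repaired. The two free phenols are easily oxidised to quinone methides and must stay masked until the end. The difficulty is twofold: C3 and C4 must be created with defined configuration in an unfunctionalised stretch of the molecule, and two aryl rings that differ by one methoxy group must end on different carbons (C2 and C7). The plan rests on the C4–C7 pair, a CH–CH2 unit between the C3 stereocentre and the syringyl ring that must also carry C5 on C4. This is the pattern a vinyl group acquires when a carbon group adds to its internal carbon, an aryl group to its terminal carbon, and boron stays on the internal carbon.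

## Retrosynthetic reasoning

**17 back to 16.** The two phenols of 17 are unmasked last. In 16 both are benzyl ethers, removed together by hydrogenolysis. Ethers are preferred to esters or silyl ethers because they survive organolithium reagents and basic oxidation, and because they keep both rings as alkoxyarenes, which the ring closure needs.

**16 back to 15 (cut O1–C2).** C2 is benzylic and para to an alkoxy donor, so it can be oxidised directly from a CH2 group and captured by the C5 hydroxyl of 15. Cutting here means C2 needs no functional group earlier and the open-chain precursor has only C3 and C4 as stereocentres. Cutting O1–C5 instead would require a C2 carbinol stereocentre to be carried through all the organometallic steps. The forward reaction must distinguish C2–H from C7–H and must close trans to the C3 methyl. The first is helped because the guaiacyl alkoxy group is coplanar with its ring while the syringyl one is twisted by two ortho methoxy groups, and because only a C2 cation has the hydroxyl within reach of a five-membered ring. The second follows from the all-trans ring being both the kinetic and the thermodynamic product.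

**15 back to 14 and 10 (cut C4–C5).** C5 is a single carbon bearing oxygen. It is traced to the C4–B bond of 10 by insertion of the carbenoid 12 (through 13) to give 14, followed by oxidation of the new primary C–B bond. Both operations keep the configuration at C4, so the problem of C4 becomes the problem of a C–B stereocentre.

**10 back to 4, 8 and 6 through 9 (cut C3–C4 and C7–aryl).** The two bonds flanking the C4–C7 unit are cut together, so that C4–C7 is the vinyl group of 8. This leaves a secondary boronate 4 with a single stereocentre and a simple aryl bromide 6, and it puts boron exactly where C5 is needed. The forward reaction must move the C3 group from boron to the internal vinyl carbon with retention, attach the aryl group to the terminal carbon, and set C4 through a chiral ferrocenyl bisphosphine–palladium catalyst.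

**4 back to 2 and 3, and 2 back to 1.** The C3–B bond is traced to the terminal alkene of 2, because eugenol 1 already has the aryl–CH2–CH=CH2 skeleton in which the terminal carbon becomes the C3 methyl group. The forward reaction must put boron on the internal carbon with control of the alkene face. That calls for a boryl–copper addition followed by protonation, since a copper hydride would place boron on the terminal carbon.

**6 back to 5, and 8 back to 7.** Bromide 6 is the benzyl ether of the commercial phenol 5. Vinyllithium 8 is made from 7 by tin–lithium exchange so that it is free of halide, which would slow the palladium step.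

## Alternatives that were turned down

**Alternative 1: (3+2) annulation of a donor–acceptor cyclopropane with a one-carbon aldehyde.**
- Disconnection: O1–C2 and C4–C5, with C5 from formaldehyde A3 and C2–C3–C4 from the trans cyclopropane diester A2.
- Forward key step: under catalysis by a tin Lewis acid, the oxygen of A3 opens A2 at the aryl-bearing carbon and the malonate carbon closes onto the carbonyl carbon, giving oxolane diester A1.
- For it: the ring forms in one stereospecific step with cheap catalysts. O1–C2 is made without an oxidant, so the choice between two benzylic positions never arises; on that point it is stronger than the chosen route.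
- Against it:
  - Opening with inversion at the aryl carbon of a trans cyclopropane gives A1 with the aryl group cis to the methyl group, so C2 would have to be inverted later.
  - C4 arrives as a quaternary malonate carbon. One ester must be excised, and the other must be taken down to a CH2 group and joined to the syringyl ring by a separate C–C coupling.
  - Enantioenriched A2 is not easy to make, and with an oxygenated aryl donor it can racemise through the ring-opened zwitterion.
- Comparison: at least six operations would follow the ring formation. The chosen route brings in C4, C7 and the syringyl ring in one event and leaves only C5 and the ring closure.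

**Alternative 2: directed hydroformylation with lactol closure.**
- Disconnection: C4–C5 and O1–C5, from the anti homoallylic alcohol A5, in which C4=C7 is an E-alkene conjugated with the syringyl ring.
- Forward key step: rhodium-catalysed hydroformylation with the C2 hydroxyl bound reversibly to a phosphinite ligand delivers the formyl group to C4. The aldehyde collapses onto the hydroxyl to give lactol A4.
- For it: A5 is a few steps from commercial materials by anti-crotylation and arylation of the terminal alkene. Both rings are in place, and the C2/C3 relationship is fixed early by a classical reaction. In step count and in the security of C2 it is as strong as or stronger than the chosen route.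
- Against it:
  - The alkene is a styrene, whose inherent preference is formylation at the benzylic carbon C7; the directing group has to overturn this on a slow 1,2-disubstituted alkene.
  - C4 is set only by 1,2-induction from C3 through the chelate.
  - A4 still needs deoxygenation at C5 under Lewis acid, next to the ionisable C2–O1 bond.
- Comparison: the chosen route sets C4 by the catalyst and forms its C–C bonds with a regiochemistry that is inherent to the metallate shift. It pays for this with a late oxidative closure.

**Alternative 3: Prins–pinacol reorganisation of a glyceraldehyde-derived aryl acetal.**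
- Disconnection: C2–C3 and C4–C5, with C7 at the aldehyde level, from dioxolane A7. The 4S configuration of A7 is assigned on the assumption that the metal-bound oxygen sits equatorial in the chair.
- Forward key step: a strong tin Lewis acid opens A7 to an aryl-stabilised oxocarbenium ion. The E-propenyl group attacks it (C2–C3), and ring contraction by migration of C5 from C7 to C4 gives formyl oxolane A6.
- For it: one chirality source sets all three centres in one operation, and a chair transition state from the E-alkene leads to the all-trans ring. In stereochemical economy it is stronger than the chosen route.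
- Against it:
  - The alkene is only 1,2-disubstituted and would develop a secondary cation at C4 next to an oxygen-bearing carbon, while the oxocarbenium ion, stabilised by a para-alkoxyaryl group, is a weak electrophile.
  - A geometrically pure E-alkene is required.
  - A6 has an epimerisable C4 and must be arylated and then deoxygenated at C7 without cleaving the equally benzylic C2–O1 bond.
- Comparison: the step count is similar. The chosen route brings C7 in as a CH2 group and forms C3–C4 and C7–aryl under catalyst control rather than through a cation cascade.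

Key step: step 5

Remark: tetravinylstannane, 4-bromo-2,6-dimethoxyphenol, chloroiodomethane and both enantiomers of the Mandyphos ligand are taken as commercial.
Remark: which Mandyphos enantiomer gives R at C4 with this migrating group is to be fixed by a trial with each; the route assumes the one that does.

## Route

Step 1
Reactants: 1 eugenol (4-allyl-2-methoxyphenol)
Product: 2 4-allyl-1-(benzyloxy)-2-methoxybenzene
Conditions: BnBr, K2CO3, acetone, reflux
Reagents that add atoms: benzyl bromide, BrCc1ccccc1
Why: Williamson ether synthesis on the phenoxide; the allyl group is inert to carbonate and no stereocentre is formed.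

Step 2
Reactants: 2 4-allyl-1-(benzyloxy)-2-methoxybenzene; 3 bis(pinacolato)diboron
Product: 4 (S)-2-{1-[4-(benzyloxy)-3-methoxyphenyl]propan-2-yl}-4,4,5,5-tetramethyl-1,3,2-dioxaborolane
Conditions: 3 (1.2 equiv), CuCl (5 mol %), P-stereogenic QuinoxP*-type bisphosphine with 5,8-trimethylsilyl groups (5 mol %, enantiomer giving S), KOt-Bu (20 mol %), MeOH (2 equiv), THF, −40 to 0 °C
Reagents that add atoms: none
Why: Copper-catalysed enantioselective Markovnikov protoboration (formal hydroboration) of an aliphatic terminal alkene: the ligand-bound boryl copper adds with boron on the internal carbon and methanol protonates the primary C–Cu bond. The ligand selects the alkene face and so sets C3 as S; a copper hydride with pinacolborane is avoided because it would deliver boron to the terminal carbon.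

Step 3
Reactants: 5 4-bromo-2,6-dimethoxyphenol
Product: 6 2-(benzyloxy)-5-bromo-1,3-dimethoxybenzene
Conditions: BnBr, K2CO3, DMF, 60 °C
Reagents that add atoms: benzyl bromide, BrCc1ccccc1
Why: Williamson ether synthesis; the flanked phenol needs the polar solvent and mild heating, and the aryl bromide is untouched.

Step 4
Reactants: 7 tetravinylstannane
Product: 8 vinyllithium (used as a titrated THF solution)
Conditions: n-BuLi (4 equiv), pentane, rt; solid washed with pentane, dissolved in THF
Reagents that add atoms: n-butyllithium, [Li]CCCC
Why: Tin–lithium exchange moves the butyl groups onto tin, and vinyllithium separates from the hydrocarbon. The reagent is free of lithium halide, which would otherwise slow the palladium step.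

Step 5
Reactants: 4 (S)-2-{1-[4-(benzyloxy)-3-methoxyphenyl]propan-2-yl}-4,4,5,5-tetramethyl-1,3,2-dioxaborolane; 8 vinyllithium; 6 2-(benzyloxy)-5-bromo-1,3-dimethoxybenzene
Product: 10 2-{(2R,3S)-4-[4-(benzyloxy)-3-methoxyphenyl]-1-[4-(benzyloxy)-3,5-dimethoxyphenyl]-3-methylbutan-2-yl}-4,4,5,5-tetramethyl-1,3,2-dioxaborolane, via vinylboron ate complex 9 (not isolated)
Conditions: 8 (1.0 equiv), THF, 0 °C to rt; then 6, Pd(OAc)2 (2 mol %), Mandyphos (2.4 mol %), NaOTf, THF, 60 °C
Reagents that add atoms: none
Why: Vinyllithium 8 adds to boron of 4 to give the four-coordinate ate complex 9; oxidative addition of 6 to the zerovalent palladium–Mandyphos complex gives an arylpalladium species (NaOTf takes up bromide) that binds the vinyl group of 9 and, as a π-acid, induces anti 1,2-migration of the C3 alkyl group from boron to the internal vinyl carbon (C3–C4) while palladium bonds to the terminal carbon; reductive elimination then forms C7–aryl and returns zerovalent palladium. The closest known reaction type is the palladium-catalysed enantioselective conjunctive cross-coupling of vinylboron ate complexes with aryl electrophiles, in which alkyl groups including secondary ones migrate; what is new is only that the migrating secondary carbon is itself a stereocentre. No ring is closed. The new stereocentre C4 is controlled by the chiral palladium complex, which chooses the face of the vinyl group it binds and hence the opposite face on which C3 arrives; the ligand enantiomer is chosen so that C4 becomes R. C3 stays S because a 1,2-metallate shift transfers the migrating carbon with retention. Three selectivities are needed: migration of the alkyl group and not of a pinacol oxygen (the sec-alkyl group is the only carbon ligand besides vinyl); conjunctive coupling over direct transfer of vinyl to palladium or β-hydride elimination (secured by the chelating ligand and the saturated boron); and catalyst control over the bias of C3 (expected to be small, since C3 carries only methyl, hydrogen and a CH2 group).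

Step 6
Reactants: 10 2-{(2R,3S)-4-[4-(benzyloxy)-3-methoxyphenyl]-1-[4-(benzyloxy)-3,5-dimethoxyphenyl]-3-methylbutan-2-yl}-4,4,5,5-tetramethyl-1,3,2-dioxaborolane; 11 chloroiodomethane
Product: 14 2-{(2R,3S)-2-[4-(benzyloxy)-3,5-dimethoxybenzyl]-4-[4-(benzyloxy)-3-methoxyphenyl]-3-methylbutyl}-4,4,5,5-tetramethyl-1,3,2-dioxaborolane, via chloromethyllithium 12 (not isolated), via chloromethylboron ate complex 13 (not isolated)
Conditions: 11 (2.5 equiv), n-BuLi (2.2 equiv), THF, −78 °C to rt
Reagents that add atoms: none
Why: Matteson homologation: iodine–lithium exchange on 11 gives carbenoid 12, which adds to boron to form 13; on warming, C4 migrates from boron to the CH2Cl carbon with loss of chloride. The 1,2-shift retains configuration, so C4 stays R and C5 is installed as a CH2–B group.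

Step 7
Reactants: 14 2-{(2R,3S)-2-[4-(benzyloxy)-3,5-dimethoxybenzyl]-4-[4-(benzyloxy)-3-methoxyphenyl]-3-methylbutyl}-4,4,5,5-tetramethyl-1,3,2-dioxaborolane
Product: 15 (2R,3S)-2-[4-(benzyloxy)-3,5-dimethoxybenzyl]-4-[4-(benzyloxy)-3-methoxyphenyl]-3-methylbutan-1-ol
Conditions: H2O2, NaOH, THF/H2O, 0 °C to rt
Reagents that add atoms: hydrogen peroxide, OO
Why: Oxidation of the primary C–B bond (hydroperoxide adds to boron, C5 shifts to oxygen) gives the alcohol; the aryl benzyl ethers and both stereocentres are inert.

Step 8
Reactants: 15 (2R,3S)-2-[4-(benzyloxy)-3,5-dimethoxybenzyl]-4-[4-(benzyloxy)-3-methoxyphenyl]-3-methylbutan-1-ol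
Product: 16 (2R,3R,4R)-2-[4-(benzyloxy)-3-methoxyphenyl]-4-[4-(benzyloxy)-3,5-dimethoxybenzyl]-3-methyloxolane
Conditions: DDQ (1.05 equiv), 4 Å MS, CH2Cl2, 0 °C to rt
Reagents that add atoms: none
Why: DDQ-mediated benzylic C–H oxidation with intramolecular etherification: hydride is abstracted from C2, para to the coplanar benzyloxy donor of the guaiacyl ring, and the C5 hydroxyl captures the cation in a 5-exo closure. C7 is less prone to oxidation because the syringyl benzyloxy group is twisted out of conjugation by its two ortho methoxy groups, and a cation there has no hydroxyl within reach of a five-membered ring. C2 forms R, trans to the C3 methyl, because oxygen adds to the face away from methyl and the all-trans ring is also the product of reversible C2–O ionisation.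

Step 9
Reactants: 16 (2R,3R,4R)-2-[4-(benzyloxy)-3-methoxyphenyl]-4-[4-(benzyloxy)-3,5-dimethoxybenzyl]-3-methyloxolane
Product: 17 4-[(2R,3R,4R)-4-(4-hydroxy-3,5-dimethoxybenzyl)-3-methyloxolan-2-yl]-2-methoxyphenol (CID53359708)
Conditions: H2 (1 atm), Pd/C, EtOAc, rt
Reagents that add atoms: none
Why: Hydrogenolysis cleaves the two aryl benzyl ethers much faster than the cyclic benzylic ether at C2; the reaction is stopped after two equivalents of hydrogen are taken up. No stereocentre is touched.

## Compound list

1 | eugenol (4-allyl-2-methoxyphenol) | C=CCc1ccc(O)c(OC)c1 | starting material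
2 | 4-allyl-1-(benzyloxy)-2-methoxybenzene | C=CCc1ccc(OCc2ccccc2)c(OC)c1 | intermediate
3 | bis(pinacolato)diboron | CC1(C)OB(OC1(C)C)B1OC(C)(C)C(C)(C)O1 | starting material
4 | (S)-2-{1-[4-(benzyloxy)-3-methoxyphenyl]propan-2-yl}-4,4,5,5-tetramethyl-1,3,2-dioxaborolane | COc1cc(C[C@H](C)B2OC(C)(C)C(C)(C)O2)ccc1OCc1ccccc1 | intermediate
5 | 4-bromo-2,6-dimethoxyphenol | COc1cc(Br)cc(OC)c1O | starting material
6 | 2-(benzyloxy)-5-bromo-1,3-dimethoxybenzene | COc1cc(Br)cc(OC)c1OCc1ccccc1 | intermediate
7 | tetravinylstannane | C=C[Sn](C=C)(C=C)C=C | starting material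
8 | vinyllithium | [Li]C=C | intermediate (reagent solution)
9 | lithium ethenyl{(2S)-1-[4-(benzyloxy)-3-methoxyphenyl]propan-2-yl}(pinacolato)borate | [Li+].COc1cc(C[C@H](C)[B-]2(C=C)OC(C)(C)C(C)(C)O2)ccc1OCc1ccccc1 | intermediate (not isolated)
10 | 2-{(2R,3S)-4-[4-(benzyloxy)-3-methoxyphenyl]-1-[4-(benzyloxy)-3,5-dimethoxyphenyl]-3-methylbutan-2-yl}-4,4,5,5-tetramethyl-1,3,2-dioxaborolane | COc1cc(C[C@H](C)[C@@H](Cc2cc(OC)c(OCc3ccccc3)c(OC)c2)B2OC(C)(C)C(C)(C)O2)ccc1OCc1ccccc1 | intermediate
11 | chloroiodomethane | ClCI | starting material
12 | chloromethyllithium | [Li]CCl | intermediate (not isolated)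
13 | lithium (chloromethyl){(2R,3S)-4-[4-(benzyloxy)-3-methoxyphenyl]-1-[4-(benzyloxy)-3,5-dimethoxyphenyl]-3-methylbutan-2-yl}(pinacolato)borate | [Li+].COc1cc(C[C@H](C)[C@@H](Cc2cc(OC)c(OCc3ccccc3)c(OC)c2)[B-]2(CCl)OC(C)(C)C(C)(C)O2)ccc1OCc1ccccc1 | intermediate (not isolated)
14 | 2-{(2R,3S)-2-[4-(benzyloxy)-3,5-dimethoxybenzyl]-4-[4-(benzyloxy)-3-methoxyphenyl]-3-methylbutyl}-4,4,5,5-tetramethyl-1,3,2-dioxaborolane | COc1cc(C[C@H](C)[C@@H](Cc2cc(OC)c(OCc3ccccc3)c(OC)c2)CB2OC(C)(C)C(C)(C)O2)ccc1OCc1ccccc1 | intermediate
15 | (2R,3S)-2-[4-(benzyloxy)-3,5-dimethoxybenzyl]-4-[4-(benzyloxy)-3-methoxyphenyl]-3-methylbutan-1-ol | COc1cc(C[C@H](C)[C@@H](Cc2cc(OC)c(OCc3ccccc3)c(OC)c2)CO)ccc1OCc1ccccc1 | intermediate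
16 | (2R,3R,4R)-2-[4-(benzyloxy)-3-methoxyphenyl]-4-[4-(benzyloxy)-3,5-dimethoxybenzyl]-3-methyloxolane | COc1cc([C@@H]2OC[C@H](Cc3cc(OC)c(OCc4ccccc4)c(OC)c3)[C@H]2C)ccc1OCc1ccccc1 | intermediate
17 | 4-[(2R,3R,4R)-4-(4-hydroxy-3,5-dimethoxybenzyl)-3-methyloxolan-2-yl]-2-methoxyphenol | COc1cc([C@@H]2OC[C@H](Cc3cc(OC)c(O)c(OC)c3)[C@H]2C)ccc1O | target

## Step count and least certain steps

Total: 9 steps. Longest linear sequence: 7 steps (1, 2, 5, 6, 7, 8, 9); steps 3 and 4 are side branches.

**Step 5 (key step).**
- What may go wrong: the 1,2-shift of a branched secondary group may be slow, so that direct transfer of the vinyl group to palladium or β-hydride elimination of the alkylpalladium intermediate takes over. Selectivity at C4 may erode if catalyst and substrate preferences oppose each other. Bromide may build up and inhibit the catalyst.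
- Fallback (sets out from 6 and 4, returns at 10): C4 is set by a chiral diamine in a lithiation–borylation instead. Bromide 6 is lithiated (n-BuLi, THF, −78 °C) and opened onto ethylene oxide (BF3·OEt2) to give 2-[4-(benzyloxy)-3,5-dimethoxyphenyl]ethan-1-ol F1. Acylation with 2,4,6-triisopropylbenzoyl chloride gives 2-[4-(benzyloxy)-3,5-dimethoxyphenyl]ethyl 2,4,6-tri(propan-2-yl)benzoate F2. Deprotonation of F2 with s-BuLi/(−)-sparteine (Et2O, −78 °C; this enantiomer is expected to give the required sense) and addition of 4 gives an ate complex. On warming, the C3 group migrates with loss of the benzoate and gives 10.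

**Step 8.**
- What may go wrong: hydride abstraction at C7 on the syringyl side, followed by Friedel–Crafts closure onto the other ring. Further oxidation of the product at C2, which is now a benzylic ether, leading to ring opening. Closure cis to the methyl group, which a trace of acid should equilibrate.
- Fallback (sets out from 5, 4 and 8, returns at 17): the syringyl ring is switched off electronically by a sulfonate.
  - Phenol 5 is tosylated (TsCl, Et3N, CH2Cl2) to 4-bromo-2,6-dimethoxyphenyl 4-methylbenzenesulfonate F3.
  - Ate complex 9 is coupled with F3 as in step 5 to give 4-{(2R,3S)-4-[4-(benzyloxy)-3-methoxyphenyl]-3-methyl-2-(4,4,5,5-tetramethyl-1,3,2-dioxaborolan-2-yl)butyl}-2,6-dimethoxyphenyl 4-methylbenzenesulfonate F4.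
  - Homologation as in step 6 gives 4-{(2R,3S)-4-[4-(benzyloxy)-3-methoxyphenyl]-3-methyl-2-[(4,4,5,5-tetramethyl-1,3,2-dioxaborolan-2-yl)methyl]butyl}-2,6-dimethoxyphenyl 4-methylbenzenesulfonate F5.
  - Oxidation as in step 7 at 0 °C gives 4-[(2R,3S)-4-[4-(benzyloxy)-3-methoxyphenyl]-2-(hydroxymethyl)-3-methylbutyl]-2,6-dimethoxyphenyl 4-methylbenzenesulfonate F6.
  - DDQ closure, now possible only on the guaiacyl side, gives 4-{[(3R,4R,5R)-5-[4-(benzyloxy)-3-methoxyphenyl]-4-methyloxolan-3-yl]methyl}-2,6-dimethoxyphenyl 4-methylbenzenesulfonate F7.
  - KOH in MeOH/THF at 60 °C removes the sulfonate and gives 4-{[(3R,4R,5R)-5-[4-(benzyloxy)-3-methoxyphenyl]-4-methyloxolan-3-yl]methyl}-2,6-dimethoxyphenol F8.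
  - Hydrogenolysis as in step 9 gives 17.

**Step 2.**
- What may go wrong: boron delivered to the terminal carbon, alkoxide-induced migration of the double bond into conjugation with the ring, or incomplete enantioselectivity (the minor enantiomer would appear as a diastereomer of 10).
- Fallback (sets out from 3 together with a commercial benzylic chloride, replaces 1 and 2, returns at 4): 1-(benzyloxy)-4-(chloromethyl)-2-methoxybenzene F9 is borylated with 3 (Pd(dba)2, tris(4-methoxyphenyl)phosphine, KOAc, toluene, 50 °C) to 2-[4-(benzyloxy)-3-methoxybenzyl]-4,4,5,5-tetramethyl-1,3,2-dioxaborolane F10. Ethyl 2,4,6-tri(propan-2-yl)benzoate F11 is lithiated with s-BuLi/(+)-sparteine (Et2O, −78 °C) and added to F10. On warming, the benzyl group migrates with loss of the benzoate and gives 4.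

**Step 9.**
- What may go wrong: hydrogenolysis of the C2–O1 benzylic ether, which would open the ring; the electron-rich aryl group activates this bond.
- Fallback (from 16 directly to 17): non-reductive debenzylation with BCl3 and pentamethylbenzene as cation scavenger in CH2Cl2 at −78 °C. Any ionisation at C2 is reversible and recloses to the all-trans ring.

## Further compounds

F1 | step 5 | 2-[4-(benzyloxy)-3,5-dimethoxyphenyl]ethan-1-ol | COc1cc(CCO)cc(OC)c1OCc1ccccc1
F2 | step 5 | 2-[4-(benzyloxy)-3,5-dimethoxyphenyl]ethyl 2,4,6-tri(propan-2-yl)benzoate | COc1cc(CCOC(=O)c2c(C(C)C)cc(C(C)C)cc2C(C)C)cc(OC)c1OCc1ccccc1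
F3 | step 8 | 4-bromo-2,6-dimethoxyphenyl 4-methylbenzenesulfonate | COc1cc(Br)cc(OC)c1OS(=O)(=O)c1ccc(C)cc1
F4 | step 8 | 4-{(2R,3S)-4-[4-(benzyloxy)-3-methoxyphenyl]-3-methyl-2-(4,4,5,5-tetramethyl-1,3,2-dioxaborolan-2-yl)butyl}-2,6-dimethoxyphenyl 4-methylbenzenesulfonate | COc1cc(C[C@H](C)[C@@H](Cc2cc(OC)c(OS(=O)(=O)c3ccc(C)cc3)c(OC)c2)B2OC(C)(C)C(C)(C)O2)ccc1OCc1ccccc1
F5 | step 8 | 4-{(2R,3S)-4-[4-(benzyloxy)-3-methoxyphenyl]-3-methyl-2-[(4,4,5,5-tetramethyl-1,3,2-dioxaborolan-2-yl)methyl]butyl}-2,6-dimethoxyphenyl 4-methylbenzenesulfonate | COc1cc(C[C@H](C)[C@@H](Cc2cc(OC)c(OS(=O)(=O)c3ccc(C)cc3)c(OC)c2)CB2OC(C)(C)C(C)(C)O2)ccc1OCc1ccccc1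
F6 | step 8 | 4-[(2R,3S)-4-[4-(benzyloxy)-3-methoxyphenyl]-2-(hydroxymethyl)-3-methylbutyl]-2,6-dimethoxyphenyl 4-methylbenzenesulfonate | COc1cc(C[C@H](C)[C@@H](Cc2cc(OC)c(OS(=O)(=O)c3ccc(C)cc3)c(OC)c2)CO)ccc1OCc1ccccc1
F7 | step 8 | 4-{[(3R,4R,5R)-5-[4-(benzyloxy)-3-methoxyphenyl]-4-methyloxolan-3-yl]methyl}-2,6-dimethoxyphenyl 4-methylbenzenesulfonate | COc1cc([C@@H]2OC[C@H](Cc3cc(OC)c(OS(=O)(=O)c4ccc(C)cc4)c(OC)c3)[C@H]2C)ccc1OCc1ccccc1
F8 | step 8 | 4-{[(3R,4R,5R)-5-[4-(benzyloxy)-3-methoxyphenyl]-4-methyloxolan-3-yl]methyl}-2,6-dimethoxyphenol | COc1cc([C@@H]2OC[C@H](Cc3cc(OC)c(O)c(OC)c3)[C@H]2C)ccc1OCc1ccccc1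
F9 | step 2 | 1-(benzyloxy)-4-(chloromethyl)-2-methoxybenzene | COc1cc(CCl)ccc1OCc1ccccc1
F10 | step 2 | 2-[4-(benzyloxy)-3-methoxybenzyl]-4,4,5,5-tetramethyl-1,3,2-dioxaborolane | COc1cc(CB2OC(C)(C)C(C)(C)O2)ccc1OCc1ccccc1
F11 | step 2 | ethyl 2,4,6-tri(propan-2-yl)benzoate | CCOC(=O)c1c(C(C)C)cc(C(C)C)cc1C(C)C
F0 | step 9 | none | none
A1 | alternative 1 | dimethyl (4R,5S)-5-[3-methoxy-4-(tosyloxy)phenyl]-4-methyldihydrofuran-3,3(2H)-dicarboxylate | COc1cc([C@H]2OCC(C(=O)OC)(C(=O)OC)[C@H]2C)ccc1OS(=O)(=O)c1ccc(C)cc1
A2 | alternative 1 | dimethyl (2R,3S)-2-[3-methoxy-4-(tosyloxy)phenyl]-3-methylcyclopropane-1,1-dicarboxylate | COc1cc([C@H]2[C@H](C)C2(C(=O)OC)C(=O)OC)ccc1OS(=O)(=O)c1ccc(C)cc1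
A3 | alternative 1 | formaldehyde | C=O
A4 | alternative 2 | (3R,4R,5R)-5-[4-(benzyloxy)-3-methoxyphenyl]-3-[4-(benzyloxy)-3,5-dimethoxybenzyl]-4-methyltetrahydrofuran-2-ol, anomeric mixture | COc1cc([C@@H]2OC(O)[C@H](Cc3cc(OC)c(OCc4ccccc4)c(OC)c3)[C@H]2C)ccc1OCc1ccccc1
A5 | alternative 2 | (1R,2R,3E)-1-[4-(benzyloxy)-3-methoxyphenyl]-4-[4-(benzyloxy)-3,5-dimethoxyphenyl]-2-methylbut-3-en-1-ol | COc1cc([C@H](O)[C@H](C)/C=C/c2cc(OC)c(OCc3ccccc3)c(OC)c2)ccc1OCc1ccccc1
A6 | alternative 3 | (3R,4R,5R)-5-[4-(benzyloxy)-3-methoxyphenyl]-4-methyltetrahydrofuran-3-carbaldehyde | COc1cc([C@@H]2OC[C@H](C=O)[C@H]2C)ccc1OCc1ccccc1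
A7 | alternative 3 | (4S)-2-[4-(benzyloxy)-3-methoxyphenyl]-4-[(E)-prop-1-en-1-yl]-1,3-dioxolane, mixture at the acetal carbon | COc1cc(C2OC[C@H](/C=C/C)O2)ccc1OCc1ccccc1
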